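The north-east run is the north-west charge shrunk by one factor, so you can estimate it from the north-west curve once you know roughly how the rate scales with the charge.

| setting | north-west | west | south | north-east |
|---|---|---|---|---|
| Z | 80.0 mM | 40.0 mM | 80.0 mM | 32.0 mM |
| X | 120 mM | 80.0 mM | 240 mM | 48.0 mM |
| time |  |  |  | 92 s |

- north-west run (time / s: [G] / mM): 15: 13.4; 31: 27.4; 46: 37.1; 61: 46.1; 77: 54.0; 92: 57.4
- west run (time / s: [G] / mM): 15: 3.5; 31: 7.5; 46: 9.4; 61: 14.6; 77: 18.0; 92: 22.0
- south run (time / s: [G] / mM): 15: 37.9; 31: 59.9; 46: 72.5; 61: 76.1; 77: 78.6; 92: 78.6

(scatter of a reading: 1 mM)

- Overall: Z + X -> G.
- Constant volume, constant temperature.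
- Bound and free are read together.
- "The second partner" is X.
- An order is taken over about fifteen percent of the charge, up and down.

- the power of [X] that the first rate follows, about the charge of the north-west run; measure it at two percent of Z made into G
- the power of [Z] that the first rate follows, about the charge of the north-west run; measure it at two percent of Z made into G (one fixed amount of G, the same in the runs compared)
- the west run starts with 40.0 mM less of Z and of X than the north-west run, and with no G. Compared where both hold the same amount of Z, once fifteen percent of what the west run was charged with has turned into G, is the west run faster, slower or alike (within a tenth)?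
- G in the north-east run at 92 s, as a share of the Z charged

I start with the north-west run, whose first chord gives 0.893 mM s⁻¹. The south run charges twice the cX, but by 15 s it has already made 37.9 mM, so a chord would undercount its start. With X in excess I treat its Z as decaying exponentially (pseudo-first-order), which gives a start of 3.42 mM s⁻¹. That reads as an order in X of 1.94. Put this back into the west run: the first-reading ratio of north-west to west, divided by the X part, leaves an order in Z of 0.803.

Now the north-east run. Its cZ and cX are both the north-west values times 0.400. At equal fractions made, I take the rate to scale as that factor to the total order m, so the fraction made per second scales as the factor to m minus one. Call this the clock factor: north-east time times it gives the matching north-west time. The first pass gives 0.203, so 92 s matches 18.7 s, and interpolating the north-west readings gives 20.8%.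

The weak link is the west reading 3.5 mM, which carries a scatter of 1 mM. Going round again with the readings at 31 s gives an order in Z of 0.735, a total order of 2.67 and a clock factor of 0.216. The matching time becomes 19.8 s, and I commit to 22.1%.

For the comparison, both runs charge X in the same excess of 40.0 mM, so equal cZ means equal cX. The north-west run reaches the point near 61 s, with cG at 46.1 mM, and climbs at 0.545 mM s⁻¹. The west run, with cG near 6 mM, climbs at 0.239 mM s⁻¹, so it is slower.

The forecast, which differs from my reckoning in the order in Z, gives 1.9, 1, slower and 23%, reasoning that “West holds its rate even as Z and X fall, so G must be speeding the reaction”.

The flask gives 1.7 in X, 0.69 in Z, slower for the west run, at a rate ratio of 0.54, and 25.7% for the north-east run.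

    Z + X → G (0.01270 M⁻¹ s⁻¹)
    Z + 2 X → G + X (1.730 M⁻² s⁻¹)
    Z + X ⇌ ZX, settled at all times (4.200 M⁻¹)
    Z + X + G → 2 G (3.170 M⁻² s⁻¹)

The order in Z stays below one because Z and X park as ZX: the north-west charge without that parking gives 1.0. The total order is then 2.42, lower than my 2.67, and the clock factor rises from 0.216 to 0.272. This clock turns 92 s into 25.0 s on the north-west curve, where interpolating the readings gives 27.7%, more than the north-east run shows, so with these orders, taken about the north-west charge, the clock overshoots. The north-east run holds 25.7% of its charged Z as G at 92 s.

The runs are simulated with constants of no real substance; scatter was added.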